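Compound numbers are those of the list after the steps. Chain numbering: C1 is the N-acyl carbon and C12 the pyrrolyl ketone carbon; O3 and O10 are the oxygens on C3 and C10; "ketal carbon" is the carbon that bears the arene, N, O3 and O10. Ipc = isopinocampheyl.

## Analysis of the target

Compound 40 is a tetracycle. A phenol-bearing benzene ring is fused to a γ-lactam (isoindolinone); a 1,3-oxazinan-4-one shares the nitrogen and the ketal carbon with that lactam; an 11-membered ring runs from the ketal carbon through O10, C10 to C4, C3 and O3. The ketal carbon is at the carboxylic acid oxidation level and sits ortho to the phenol, so it is in effect the hindered carbonyl of a 3-hydroxyphthalimide turned into a mixed ketal. There are six stereocentres: C3 (R) and C4 (S) are anti; C9, C10 and C11 (all R) form an anti,anti methyl–oxygen–methyl triad; the ketal carbon is S. On the oxazinanone ring O10 is axial at the ketal carbon, trans to the C4-bearing substituent on C3 and syn to H-3. Because the aryl carbon and the nitrogen lie in the imide plane, this is the epimer that keeps the C3 substituent equatorial, that is, the thermodynamically preferred one. Sensitive groups are the N-acyl lactam (nucleophiles, bases), the ketal (acid), the β-alkoxy ketone with its enolisable C11 centre (base, loss of O10), the pyrrole N–H and the phenol. The hard points are the crowded ketal carbon next to the oxygenated arene, the question of which of the two phthaloyl carbons becomes the ketal, and the medium ring. The strategy rests on the C5–C8 tetramethylene of the 11-membered ring: it carries no functionality, so C7 can be joined to C8 last, after the ketal carbon already holds O10 as an exocyclic alkoxy group.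

## Retrosynthetic reasoning

40 ⇒ 39. The C7–C8 single bond and the free phenol are traced back to a ring alkene and a benzyl ether. One neutral reduction then ends the synthesis; the imide, the ketal and the C11 centre tolerate it, and the alkene geometry of 39 does not matter.

39 ⇒ 38. The C7=C8 bond is cut. It lies in the only unfunctionalised stretch of the macrocycle and far from every stereocentre, whereas a cut at a C–O bond of the ketal would close the medium ring at the most hindered atom. Forward, the butenyl terminus and the C9 vinyl group of 38 must be joined by alkene metathesis with loss of the two terminal CH2 groups.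

38 ⇒ 21 + 37. The O10–ketal carbon bond is cut. This divides the molecule into two fragments of similar size and uses the one carbon that ionises easily. Forward, the methoxy group of 21 is exchanged for the hindered secondary hydroxyl of 37 under reversible acidic conditions, so the ketal carbon can settle in its more stable configuration, which is that of 40.

21 ⇒ 19 ⇒ 16 + 5. In 21 the O3–ketal carbon bond is cut (back to dimethyl ketal 19, through hydroxy ketal 20) and then the N–C1 bond (to acid 16 and lactam 5). Forward, the N–H of 5 is acylated, and release of the C3 hydroxyl closes the six-membered ring by internal exchange of one methoxy group.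

5 ⇒ 3 ⇒ 2 ⇒ 1. The ketal carbon of 5 is traced to the nitrile carbon of 3 and the lactam carbonyl to its ester carbon. A precursor with two carbonyl groups on the benzene ring would leave the choice to the substrate, and the carbonyl next to the benzyloxy group is the less electrophilic and the more hindered one. In 3 the two carbons differ in kind, so the regiochemistry is fixed by construction. Ester 3 comes from bromide 2 by carbonylation, and 2 from 1 by displacement of the fluorine ortho to the nitrile.

16 ⇒ 13 ⇒ 10 ⇒ 9 ⇒ 6 + 7 (+ 11). The C6–C7 bond is cut: the butenyl chain of 13 is the vinyl group of 10 plus the two carbons of 11. The C3–C4 bond is cut next: crotylation of the achiral aldehyde 6 with the shelf-stable boronate 7 under catalyst control sets both stereocentres of 9 in one step. C1 travels as a protected primary alcohol and is oxidised late.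

37 ⇒ 33 + 34; 33 ⇒ 31 ⇒ 30 ⇒ 25 + 26; 25 ⇒ 22. The C12–pyrrole bond is cut to acid 33 and pyrrole 34. The C9–C10 bond is cut to aldehyde 25 and a crotyl unit from 26. Here the crotylation has to deliver the anti,anti triad against the small intrinsic bias of the aldehyde, so the stoichiometric crotylborane 28 made from 26 is used instead of a catalytic method. The C11 centre of 25 is that of ester 22.

## Alternatives that were turned down

Alternative 1: The benzene ring itself is disconnected. Macrobicycle A1 carries a (triisopropylsilyloxy)ethynyl group on the ketal carbon and a 2-pyranone-6-carbonyl group on nitrogen. An intramolecular [4+2] cycloaddition between pyranone and ynol ether, followed by cycloreversion with loss of the lactone bridge, would give the arene and the lactam ring at once as silyl ether A2. In its favour: the step is thermal and reagent-free, the electron-rich alkyne matches the electron-poor diene, and the position of the phenol oxygen follows from the alkyne polarity and the tether. On regiochemical certainty of the arene it is at least as strong as the chosen route, which answers the same question with nitrile 3. Against it: A1 needs an alkynyl-substituted orthoamide carbon inside an 11-membered ring that is already closed, the silyl ynol ether is hydrolytically and thermally labile, and the hindered nitrogen must be acylated by a pyranone acid derivative. The medium ring must also be closed earlier by a separate reaction on a more fragile substrate. The chosen route takes the arene from a catalogue benzonitrile, is shorter, and confines its risk to one catalytic ring closure.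

Alternative 2: The O10–ketal carbon bond is disconnected together with the macrocycle. Anodic (Hofer–Moest type) decarboxylation of tricyclic α-alkoxy acid A3 would give the cation at the ketal carbon, and the C10 hydroxyl would trap it to form the doubly protected target A4. In its favour: the hindered C–O bond forms intramolecularly and irreversibly without acid. On this point it is stronger than the chosen route, whose step 19 is an intermolecular exchange with a crowded alcohol. Against it: an 11-membered ring must close on a short-lived cation in competition with the electrolyte solvent; the pyrrole and the aryl silyl ether are oxidisable; A3 needs a quaternary α-alkoxy-α-amido arylacetic acid; two deprotections follow. What the chosen route offers instead is thermodynamic control of the ketal carbon in an open system and a ring closure that has no competing nucleophile.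

Alternative 3: The aryl–ketal carbon bond and the lactam N–C(=O) bond are disconnected, so the arene arrives last. The arylmagnesium species from iodide A5 would add to the C=N carbon of the macrobicyclic 2-alkoxy-1,3-oxazin-4-one A6, and the magnesium amide would close onto the ortho ester to give benzyl ether A7. In its favour: it is the most convergent plan, it forms two bonds and a ring in one step, and the substitution pattern of A5 fixes the regiochemistry; on convergence it is stronger than the chosen route. Against it: no reliable method exists for a macrocyclic acyl iminocarbonate such as A6. The Grignard reagent also meets a ketone, an acidic N–H and an enolisable β-alkoxy ketone. The ketal stereocentre would be set by kinetic facial attack with no means of correction, and a 2,6-disubstituted aryl nucleophile must attack a hindered carbon. The chosen route forms the ketal carbon under equilibrating conditions and keeps organometallic reagents away from the ketopyrrole.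

Key step: step 20

Remark: aldehyde 6 is treated as a catalogue compound.
Remark: in step 4 the (S)-configured phosphoric acid is taken on the hydrogen-bonded chair model, in which the (R)-acid delivers the allyl unit to the Re face of an aldehyde; the route needs the Si face.
Remark: 39 is drawn with a Z alkene, but both geometries converge on 40 in step 21; 21 is drawn as its more stable ketal epimer, and either epimer serves in step 19, which re-equilibrates that carbon.

## Steps

Step 1
Reactants: 1 2-bromo-6-fluorobenzonitrile
Product: 2 2-(benzyloxy)-6-bromobenzonitrile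
Conditions: BnOH, NaH, THF, 0 °C → rt
Reagents that add atoms: benzyl alcohol, OCc1ccccc1
Why: Nucleophilic aromatic substitution by addition–elimination: the fluorine ortho to the nitrile is displaced by the alkoxide far faster than bromine, which puts the future phenol oxygen next to the nitrile carbon.

Step 2
Reactants: 2 2-(benzyloxy)-6-bromobenzonitrile
Product: 3 methyl 3-(benzyloxy)-2-cyanobenzoate
Conditions: CO (1 atm), Pd(OAc)2 (3 mol %), Xantphos (6 mol %), Et3N, MeOH, 70 °C
Reagents that add atoms: carbon monoxide, [C-]#[O+]; methanol, CO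
Why: Palladium-catalysed alkoxycarbonylation of an aryl bromide (oxidative addition, CO insertion, methanolysis of the acyl complex); the nitrile and the benzyl ether are inert and the small ortho cyano group does not block insertion.

Step 3
Reactants: 3 methyl 3-(benzyloxy)-2-cyanobenzoate
Product: 5 4-(benzyloxy)-3,3-dimethoxyisoindolin-1-one, via 4-(benzyloxy)-3-methoxy-1H-isoindol-1-one 4 (not isolated)
Conditions: NaOMe (0.3 equiv), MeOH, 0 °C → rt; AcOH quench
Reagents that add atoms: methanol, CO
Why: Base-catalysed Pinner-type addition of methoxide to the nitrile, 5-exo acylation of the imidate nitrogen by the neighbouring ester to acyl imidate 4, and addition of methanol across its electrophilic C=N. The ketal carbon is therefore the former nitrile carbon, so its position next to the benzyloxy group is fixed by construction.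

Step 4
Reactants: 6 3-[(4-methoxybenzyl)oxy]propanal; 7 (E)-crotylboronic acid pinacol ester
Product: 9 (3R,4S)-1-[(4-methoxybenzyl)oxy]-4-methylhex-5-en-3-ol, via pinacol borate ester 8 (not isolated)
Conditions: 7 (1.2 equiv), (S)-3,3′-bis(2,4,6-triisopropylphenyl)-1,1′-binaphthyl-2,2′-diyl hydrogen phosphate (5 mol %), toluene, −30 °C; then H2O, rt
Reagents that add atoms: none
Why: Chiral phosphoric acid-catalysed crotylboration of an aldehyde with a pinacol crotylboronate: the acid hydrogen-bonds to a boronate oxygen and to the formyl hydrogen in a closed chair transition state, so the E geometry of the crotyl unit gives the 3,4-anti relationship. The (S)-configured binaphthyl pocket directs the crotyl group to the Si face of the aldehyde, which sets 3R and hence 4S, and water then hydrolyses the borate ester 8.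

Step 5
Reactants: 9 (3R,4S)-1-[(4-methoxybenzyl)oxy]-4-methylhex-5-en-3-ol
Product: 10 triethyl{[(3R,4S)-1-[(4-methoxybenzyl)oxy]-4-methylhex-5-en-3-yl]oxy}silane
Conditions: TESCl, imidazole, 4-(dimethylamino)pyridine (cat.), DMF, rt
Reagents that add atoms: chlorotriethylsilane, CC[Si](Cl)(CC)CC
Why: Silylation of a secondary alcohol; the triethylsilyl ether survives the basic, oxidative and mildly acidic steps that follow and is removed later by mild acid.

Step 6
Reactants: 10 triethyl{[(3R,4S)-1-[(4-methoxybenzyl)oxy]-4-methylhex-5-en-3-yl]oxy}silane; 11 vinyl bromide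
Product: 13 triethyl{[(3R,4S)-1-[(4-methoxybenzyl)oxy]-4-methyloct-7-en-3-yl]oxy}silane, via B-alkyl-9-borabicyclononane 12 (not isolated)
Conditions: 9-BBN-H, THF, 0 °C → rt; then 11 (1 M in THF), PdCl2(dppf) (5 mol %), aq K3PO4, DMF, rt
Reagents that add atoms: none
Why: Anti-Markovnikov hydroboration of the vinyl group followed by B-alkyl Suzuki–Miyaura coupling with the vinyl halide adds the two carbons that turn the vinyl group into the but-3-enyl chain; no stereocentre is touched.

Step 7
Reactants: 13 triethyl{[(3R,4S)-1-[(4-methoxybenzyl)oxy]-4-methyloct-7-en-3-yl]oxy}silane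
Product: 14 (3R,4S)-4-methyl-3-[(triethylsilyl)oxy]oct-7-en-1-ol
Conditions: DDQ, CH2Cl2–pH 7 buffer, 0 °C
Reagents that add atoms: none
Why: Oxidative cleavage of the p-methoxybenzyl ether (hydride abstraction from the electron-rich benzylic position, then hydrolysis); the silyl ether and the terminal alkene are not oxidised.

Step 8
Reactants: 14 (3R,4S)-4-methyl-3-[(triethylsilyl)oxy]oct-7-en-1-ol
Product: 15 (3R,4S)-4-methyl-3-[(triethylsilyl)oxy]oct-7-enal
Conditions: Dess–Martin periodinane, CH2Cl2, 0 °C → rt
Reagents that add atoms: none
Why: Dess–Martin oxidation of a primary alcohol under near-neutral conditions, which avoids β-elimination of the silyloxy group.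

Step 9
Reactants: 15 (3R,4S)-4-methyl-3-[(triethylsilyl)oxy]oct-7-enal
Product: 16 (3R,4S)-4-methyl-3-[(triethylsilyl)oxy]oct-7-enoic acid
Conditions: NaClO2, NaH2PO4, 2-methylbut-2-ene, t-BuOH–H2O, 0 °C → rt
Reagents that add atoms: sodium chlorite, [Na+].[O-]Cl=O
Why: Pinnick oxidation of the aldehyde; the excess alkene scavenger takes up the hypochlorous acid, so the terminal alkene of the substrate is spared.

Step 10
Reactants: 16 (3R,4S)-4-methyl-3-[(triethylsilyl)oxy]oct-7-enoic acid; 5 4-(benzyloxy)-3,3-dimethoxyisoindolin-1-one
Product: 19 4-(benzyloxy)-3,3-dimethoxy-2-{(3R,4S)-4-methyl-3-[(triethylsilyl)oxy]oct-7-enoyl}isoindolin-1-one, via mixed pivalic anhydride 17 (not isolated), via lithium lactamide 18 (not isolated)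
Conditions: 16, t-BuCOCl, Et3N, THF, −20 °C; 5, LiN(SiMe3)2, THF, −78 °C; combine, −78 → −20 °C
Reagents that add atoms: none
Why: N-acylation of a lithium lactamide by a mixed pivalic anhydride, as in the acylation of lithiated oxazolidinones; attack goes to the unhindered CH2–C=O carbonyl, and the low temperature keeps the lithiated ketal from expelling methoxide.

Step 11
Reactants: 19 4-(benzyloxy)-3,3-dimethoxy-2-{(3R,4S)-4-methyl-3-[(triethylsilyl)oxy]oct-7-enoyl}isoindolin-1-one
Product: 21 (2R,10bR)-10-(benzyloxy)-2-[(2S)-hex-5-en-2-yl]-10b-methoxy-2,3-dihydro-[1,3]oxazino[2,3-a]isoindole-4,6-dione, via hydroxy dimethyl ketal 20 (not isolated)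
Conditions: camphor-10-sulfonic acid (0.1 equiv), MeOH–CH2Cl2 (1:4), 0 °C → rt; then evaporation, CH2Cl2, 4 Å molecular sieves, rt
Reagents that add atoms: none
Why: Acid-catalysed methanolysis of the silyl ether frees the C3 hydroxyl, which displaces one methoxy group through the aryl-stabilised oxocarbenium ion (intramolecular transketalisation, six-membered ring). The ketal carbon equilibrates to the epimer with axial methoxy trans to the equatorial hexenyl chain.

Step 12
Reactants: 22 methyl (S)-3-hydroxy-2-methylpropanoate
Product: 23 methyl (S)-3-[(tert-butyldimethylsilyl)oxy]-2-methylpropanoate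
Conditions: TBSCl, imidazole, CH2Cl2, rt
Reagents that add atoms: tert-butylchlorodimethylsilane, CC(C)(C)[Si](C)(C)Cl
Why: Silylation of the primary alcohol under conditions too mild to epimerise the α-centre.

Step 13
Reactants: 23 methyl (S)-3-[(tert-butyldimethylsilyl)oxy]-2-methylpropanoate
Product: 24 (R)-3-[(tert-butyldimethylsilyl)oxy]-2-methylpropan-1-ol
Conditions: i-Bu2AlH (2.5 equiv), CH2Cl2, −78 → 0 °C; aq KNaC4H4O6
Reagents that add atoms: none
Why: Full hydride reduction of the ester to the primary alcohol; the stereocentre is not enolisable under these conditions, and the descriptor changes only because the priorities change.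

Step 14
Reactants: 24 (R)-3-[(tert-butyldimethylsilyl)oxy]-2-methylpropan-1-ol
Product: 25 (S)-3-[(tert-butyldimethylsilyl)oxy]-2-methylpropanal
Conditions: (COCl)2, DMSO, CH2Cl2, −78 °C; i-Pr2NEt, −78 → −30 °C; used crude
Reagents that add atoms: none
Why: Swern oxidation; the hindered amine and the low temperature limit enolisation of the α-methyl aldehyde, which is used at once.

Step 15
Reactants: 25 (S)-3-[(tert-butyldimethylsilyl)oxy]-2-methylpropanal; 26 (E)-but-2-ene
Product: 30 (2S,3R,4R)-1-[(tert-butyldimethylsilyl)oxy]-2,4-dimethylhex-5-en-3-ol, via (E)-but-2-enylpotassium 27 (not isolated), via (E)-crotyl-(+)-Ipc2-borane 28 (not isolated), via borinate ester 29 (not isolated)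
Conditions: 26, n-BuLi, KOt-Bu, THF, −78 → −45 °C; (+)-Ipc2BOMe, −78 °C; BF3·OEt2; 25, −78 °C; then NaOH, H2O2, rt
Reagents that add atoms: none
Why: Brown crotylboration under reagent control: the E-crotyl unit gives the C9/C10 anti relationship through the chair transition state, and the ligands derived from (−)-α-pinene enforce Re-face attack against the weak Felkin preference of the aldehyde. C10 is thus set anti to the existing C11 methyl, completing the anti,anti triad.

Step 16
Reactants: 30 (2S,3R,4R)-1-[(tert-butyldimethylsilyl)oxy]-2,4-dimethylhex-5-en-3-ol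
Product: 31 (2S,3R,4R)-2,4-dimethylhex-5-ene-1,3-diol
Conditions: Bu4NF, THF, 0 °C → rt
Reagents that add atoms: none
Why: Fluoride cleavage of the primary silyl ether; nothing in the substrate is base-sensitive at this stage.

Step 17
Reactants: 31 (2S,3R,4R)-2,4-dimethylhex-5-ene-1,3-diol
Product: 33 (2R,3R,4R)-3-hydroxy-2,4-dimethylhex-5-enoic acid, via hydroxy aldehyde 32 (not isolated)
Conditions: 2,2,6,6-tetramethylpiperidin-1-oxyl (0.2 equiv), PhI(OAc)2 (2.2 equiv), MeCN–H2O (1:1), rt
Reagents that add atoms: water, O
Why: Oxoammonium (TEMPO) oxidation, which selects the primary hydroxyl over the hindered secondary one; the aldehyde hydrate is oxidised on to the acid in the aqueous medium, and the mild acidity does not epimerise C11.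

Step 18
Reactants: 33 (2R,3R,4R)-3-hydroxy-2,4-dimethylhex-5-enoic acid; 34 pyrrole
Product: 37 (2R,3R,4R)-3-hydroxy-2,4-dimethyl-1-(1H-pyrrol-2-yl)hex-5-en-1-one, via pyrrol-1-ylmagnesium bromide 35 (not isolated), via S-(pyridin-2-yl) thioester 36 (not isolated)
Conditions: 33, 2,2′-dipyridyl disulfide, PPh3, CH2Cl2, rt; solution added to 35 (from 34 and EtMgBr, THF–toluene, 0 °C; 4 equiv) at −78 °C; aq NH4Cl
Reagents that add atoms: none
Why: Ketone synthesis from a 2-pyridyl thioester and a pyrrolyl Grignard reagent: magnesium chelation by the pyridyl nitrogen activates the thioester for C2-acylation of the ambident pyrrolyl anion at low temperature. The N-magnesio 2-acylpyrrole formed is too electron-poor to add again, and excess reagent covers the free hydroxyl.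

Step 19
Reactants: 21 (2R,10bR)-10-(benzyloxy)-2-[(2S)-hex-5-en-2-yl]-10b-methoxy-2,3-dihydro-[1,3]oxazino[2,3-a]isoindole-4,6-dione; 37 (2R,3R,4R)-3-hydroxy-2,4-dimethyl-1-(1H-pyrrol-2-yl)hex-5-en-1-one
Product: 38 (2R,10bS)-10-(benzyloxy)-10b-{[(3R,4R,5R)-3,5-dimethyl-6-oxo-6-(1H-pyrrol-2-yl)hex-1-en-4-yl]oxy}-2-[(2S)-hex-5-en-2-yl]-2,3-dihydro-[1,3]oxazino[2,3-a]isoindole-4,6-dione
Conditions: 21 (1.0 equiv), 37 (1.5 equiv), camphor-10-sulfonic acid (0.2 equiv), 5 Å molecular sieves, toluene, 45 °C
Reagents that add atoms: none
Why: Acid-catalysed transketalisation: 21 ionises to the oxocarbenium ion stabilised by O3 and the arene, the hydroxyl of 37 captures it, and the sieves remove methanol to drive the exchange. The reversible conditions should deliver the more stable ketal epimer, with axial O10 trans to the equatorial hexenyl chain, which is the configuration of 40.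

Step 20
Reactants: 38 (2R,10bS)-10-(benzyloxy)-10b-{[(3R,4R,5R)-3,5-dimethyl-6-oxo-6-(1H-pyrrol-2-yl)hex-1-en-4-yl]oxy}-2-[(2S)-hex-5-en-2-yl]-2,3-dihydro-[1,3]oxazino[2,3-a]isoindole-4,6-dione
Product: 39 7,8-didehydro derivative of the O-benzyl ether of 40 (Z alkene drawn)
Conditions: RuCl2(=CHPh)(PCy3)(H2IMes) (second-generation Grubbs catalyst, 10 mol %), 1,4-benzoquinone (20 mol %), CH2Cl2 (1 mM), 40 °C
Reagents that add atoms: none
Why: The ruthenium benzylidene loads on the unhindered butenyl terminus (C7); the new alkylidene engages the C9 vinyl group in an intramolecular [2+2] cycloaddition, and cycloreversion of the ruthenacyclobutane forms C7=C8 and releases ethene, whose escape makes the closure irreversible. This is ordinary ring-closing alkene metathesis to a medium ring. The ring closed is the 11-membered ring (C3 to C10, O10, the ketal carbon and O3), formed by head-to-head union of two terminal alkenes so that the new double bond is endocyclic. No stereocentre is created, and the alkene geometry is of no consequence because step 21 saturates the bond. The step needs ring closure to outrun intermolecular metathesis; this is secured by high dilution and by the two tethers leaving one ketal carbon through geminal oxygens (axial O10, equatorial chain on the neighbouring ring carbon), which holds the termini within reach. Chemoselectivity is not an issue, since 38 has only two alkenes and the imide, benzyl ether and 2-acylpyrrole do not bind the catalyst strongly. The benzoquinone suppresses hydride-mediated double-bond migration, which could otherwise erode the C9 centre or give ring-contracted products.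

Step 21
Reactants: 39 7,8-didehydro derivative of the O-benzyl ether of 40
Product: 40 CNP0418824.1 (3R,4S,9R,10R,11R; ketal carbon S)
Conditions: H2 (1 atm), 10% Pd/C, NaHCO3, EtOAc, rt
Reagents that add atoms: none
Why: Heterogeneous hydrogenation saturates the disubstituted ring alkene and hydrogenolyses the aryl benzyl ether in one operation. The solid NaHCO3 keeps the medium neutral, so the benzylic ketal C–O bonds (which need acid assistance to cleave) and the acylpyrrole should be left alone.

## Compound list

1 | 2-bromo-6-fluorobenzonitrile | N#Cc1c(F)cccc1Br | starting material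
2 | 2-(benzyloxy)-6-bromobenzonitrile | N#Cc1c(Br)cccc1OCc2ccccc2 | intermediate
3 | methyl 3-(benzyloxy)-2-cyanobenzoate | COC(=O)c1cccc(OCc2ccccc2)c1C#N | intermediate
4 | 4-(benzyloxy)-3-methoxy-1H-isoindol-1-one | COC1=NC(=O)c2cccc(OCc3ccccc3)c12 | intermediate
5 | 4-(benzyloxy)-3,3-dimethoxyisoindolin-1-one | COC1(OC)NC(=O)c2cccc(OCc3ccccc3)c12 | intermediate
6 | 3-[(4-methoxybenzyl)oxy]propanal | COc1ccc(COCCC=O)cc1 | starting material
7 | (E)-crotylboronic acid pinacol ester, 2-[(2E)-but-2-en-1-yl]-4,4,5,5-tetramethyl-1,3,2-dioxaborolane | C/C=C/CB1OC(C)(C)C(C)(C)O1 | starting material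
8 | 2-{[(3R,4S)-1-[(4-methoxybenzyl)oxy]-4-methylhex-5-en-3-yl]oxy}-4,4,5,5-tetramethyl-1,3,2-dioxaborolane (pinacol borate ester of 9) | C=C[C@H](C)[C@H](OB1OC(C)(C)C(C)(C)O1)CCOCc2ccc(OC)cc2 | intermediate
9 | (3R,4S)-1-[(4-methoxybenzyl)oxy]-4-methylhex-5-en-3-ol | C=C[C@H](C)[C@H](O)CCOCc1ccc(OC)cc1 | intermediate
10 | triethyl{[(3R,4S)-1-[(4-methoxybenzyl)oxy]-4-methylhex-5-en-3-yl]oxy}silane | C=C[C@H](C)[C@H](O[Si](CC)(CC)CC)CCOCc1ccc(OC)cc1 | intermediate
11 | vinyl bromide | C=CBr | starting material
12 | 9-{(3S,4R)-6-[(4-methoxybenzyl)oxy]-3-methyl-4-[(triethylsilyl)oxy]hexyl}-9-borabicyclo[3.3.1]nonane | C1CCC2CCCC1B2CC[C@H](C)[C@H](O[Si](CC)(CC)CC)CCOCc3ccc(OC)cc3 | intermediate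
13 | triethyl{[(3R,4S)-1-[(4-methoxybenzyl)oxy]-4-methyloct-7-en-3-yl]oxy}silane | C=CCC[C@H](C)[C@H](O[Si](CC)(CC)CC)CCOCc1ccc(OC)cc1 | intermediate
14 | (3R,4S)-4-methyl-3-[(triethylsilyl)oxy]oct-7-en-1-ol | C=CCC[C@H](C)[C@H](O[Si](CC)(CC)CC)CCO | intermediate
15 | (3R,4S)-4-methyl-3-[(triethylsilyl)oxy]oct-7-enal | C=CCC[C@H](C)[C@H](O[Si](CC)(CC)CC)CC=O | intermediate
16 | (3R,4S)-4-methyl-3-[(triethylsilyl)oxy]oct-7-enoic acid | C=CCC[C@H](C)[C@H](O[Si](CC)(CC)CC)CC(=O)O | intermediate
17 | mixed anhydride of 16 with pivalic acid | C=CCC[C@H](C)[C@H](O[Si](CC)(CC)CC)CC(=O)OC(=O)C(C)(C)C | intermediate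
18 | lithium salt of 5 (N-lithio lactam) | [Li+].COC1(OC)[N-]C(=O)c2cccc(OCc3ccccc3)c12 | intermediate
19 | 4-(benzyloxy)-3,3-dimethoxy-2-{(3R,4S)-4-methyl-3-[(triethylsilyl)oxy]oct-7-enoyl}isoindolin-1-one | C=CCC[C@H](C)[C@H](O[Si](CC)(CC)CC)CC(=O)N1C(=O)c2cccc(OCc3ccccc3)c2C1(OC)OC | intermediate
20 | 4-(benzyloxy)-2-[(3R,4S)-3-hydroxy-4-methyloct-7-enoyl]-3,3-dimethoxyisoindolin-1-one | C=CCC[C@H](C)[C@H](O)CC(=O)N1C(=O)c2cccc(OCc3ccccc3)c2C1(OC)OC | intermediate
21 | (2R,10bR)-10-(benzyloxy)-2-[(2S)-hex-5-en-2-yl]-10b-methoxy-2,3-dihydro-[1,3]oxazino[2,3-a]isoindole-4,6-dione | C=CCC[C@H](C)[C@H]2CC(=O)N3C(=O)c4cccc(OCc5ccccc5)c4[C@@]3(OC)O2 | intermediate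
22 | methyl (S)-3-hydroxy-2-methylpropanoate | COC(=O)[C@@H](C)CO | starting material
23 | methyl (S)-3-[(tert-butyldimethylsilyl)oxy]-2-methylpropanoate | COC(=O)[C@@H](C)CO[Si](C)(C)C(C)(C)C | intermediate
24 | (R)-3-[(tert-butyldimethylsilyl)oxy]-2-methylpropan-1-ol | OC[C@@H](C)CO[Si](C)(C)C(C)(C)C | intermediate
25 | (S)-3-[(tert-butyldimethylsilyl)oxy]-2-methylpropanal | O=C[C@@H](C)CO[Si](C)(C)C(C)(C)C | intermediate
26 | (E)-but-2-ene | C/C=C/C | starting material
27 | (E)-but-2-enylpotassium | C/C=C/C[K] | intermediate
28 | (E)-but-2-enylbis(isopinocampheyl)borane, (+)-Ipc2B series from (−)-α-pinene | C/C=C/CB([C@H]1C[C@H]2C[C@@H]([C@@H]1C)C2(C)C)[C@H]3C[C@H]4C[C@@H]([C@@H]3C)C4(C)C | intermediate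
29 | bis(isopinocampheyl)borinate ester of 30, (+)-Ipc series | O([C@H]([C@H](C)C=C)[C@@H](C)CO[Si](C)(C)C(C)(C)C)B([C@H]1C[C@H]2C[C@@H]([C@@H]1C)C2(C)C)[C@H]3C[C@H]4C[C@@H]([C@@H]3C)C4(C)C | intermediate
30 | (2S,3R,4R)-1-[(tert-butyldimethylsilyl)oxy]-2,4-dimethylhex-5-en-3-ol | O[C@H]([C@H](C)C=C)[C@@H](C)CO[Si](C)(C)C(C)(C)C | intermediate
31 | (2S,3R,4R)-2,4-dimethylhex-5-ene-1,3-diol | O[C@H]([C@H](C)C=C)[C@@H](C)CO | intermediate
32 | (2R,3R,4R)-3-hydroxy-2,4-dimethylhex-5-enal | O[C@H]([C@H](C)C=C)[C@@H](C)C=O | intermediate
33 | (2R,3R,4R)-3-hydroxy-2,4-dimethylhex-5-enoic acid | O[C@H]([C@H](C)C=C)[C@@H](C)C(=O)O | intermediate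
34 | pyrrole | c1cc[nH]c1 | starting material
35 | pyrrol-1-ylmagnesium bromide | Br[Mg]n1cccc1 | intermediate
36 | S-(pyridin-2-yl) (2R,3R,4R)-3-hydroxy-2,4-dimethylhex-5-enethioate | O[C@H]([C@H](C)C=C)[C@@H](C)C(=O)Sc1ccccn1 | intermediate
37 | (2R,3R,4R)-3-hydroxy-2,4-dimethyl-1-(1H-pyrrol-2-yl)hex-5-en-1-one | O[C@H]([C@H](C)C=C)[C@@H](C)C(=O)c1ccc[nH]1 | intermediate
38 | (2R,10bS)-10-(benzyloxy)-10b-{[(3R,4R,5R)-3,5-dimethyl-6-oxo-6-(1H-pyrrol-2-yl)hex-1-en-4-yl]oxy}-2-[(2S)-hex-5-en-2-yl]-2,3-dihydro-[1,3]oxazino[2,3-a]isoindole-4,6-dione (metathesis precursor) | C=CCC[C@H](C)[C@H]2CC(=O)N3C(=O)c4cccc(OCc5ccccc5)c4[C@@]3(O[C@H]([C@H](C)C=C)[C@@H](C)C(=O)c1ccc[nH]1)O2 | intermediate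
39 | 7,8-didehydro derivative of the O-benzyl ether of 40 (Z drawn) | C[C@@H]1/C=C\CC[C@H](C)[C@H]2CC(=O)N3C(=O)c4cccc(OCc5ccccc5)c4[C@@]3(O[C@H]1[C@@H](C)C(=O)c1ccc[nH]1)O2 | intermediate
40 | CNP0418824.1 | C[C@@H]1CCCC[C@H](C)[C@H]2CC(=O)N3C(=O)c4cccc(O)c4[C@@]3(O[C@H]1[C@@H](C)C(=O)c1ccc[nH]1)O2 | target

## Step count and least certain steps

Total step count: 21. Longest linear sequence: 11 steps (steps 4 to 11, then 19 to 21, from aldehyde 6).

Step 20 (key step). The most likely failure is intermolecular metathesis through the unhindered butenyl terminus (dimers, oligomers) outrunning closure of the strained 11-membered ring, because the C9 vinyl group is branched at the allylic carbon and sits next to the crowded ketal oxygen. Fallback: the order of the two unions is reversed. Setting out from 21 and 37, cross-metathesis with RuCl2(=CH-o-OiPrC6H4)(H2IMes) joins the butenyl terminus of 21 to the vinyl group of 37 and gives the open-chain hydroxy methoxy ketal F1. Acid-catalysed internal exchange of the methoxy group by the C10 hydroxyl (camphor-10-sulfonic acid, 5 Å sieves, high dilution) then closes the ring through the O10–ketal bond and gives the E-configured macrocycle F2. Hydrogenation of F2 as in step 21 returns to the route at 40.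

Step 19. The exchange may stall: the equilibrium with a secondary hydroxyl flanked by two branched carbons is unfavourable, capture of the crowded cation is slow, and long heating with acid invites dehydration or C11 epimerisation of 37. Fallback: an irreversible donor replaces the equilibrium. Setting out from 21, exchange with PhSH and BF3·OEt2 gives the S-phenyl monothioketal F3. Activation of F3 with MeOTf and 2,6-di-tert-butyl-4-methylpyridine in the presence of 37 and 4 Å sieves at −40 °C generates the same cation and traps it kinetically, anti to the hexenyl chain, returning at 38.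

Step 10. The lithiated lactam may expel methoxide (reversion towards 4), and acylation at the nitrogen next to the ketal carbon may be slow, so that 5 is recovered or the acyl group is lost as an ester. Fallback: the nitrogen is brought in on the acid. Setting out from 16 (through anhydride 17 and NH3), the primary amide F4 is made. Its sodium salt (NaH, THF) is acylated by ester 3, and the imide nitrogen then adds to the ortho nitrile to give the N-acyl-3-iminoisoindolinone F5. Camphor-10-sulfonic acid (1.1 equiv) in MeOH removes the silyl group from F5; the hydroxyl adds to the amidine carbon, ammonia is lost and methanol is taken up, returning at 21.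

Step 15. Facial selectivity may be poor, since the reagent must override the Felkin preference of aldehyde 25 to give the anti,anti triad, and 25 can epimerise before it reacts. Fallback: a chiral allenylmetal replaces the crotylborane. Setting out from 25, the allenylzinc reagent formed from (S)-but-3-yn-2-yl methanesulfonate with Pd(OAc)2, PPh3 and Et2Zn (anti-selective addition of Marshall type) should give the anti,anti homopropargylic alcohol F6. Semi-hydrogenation of F6 (H2, Pd/CaCO3 poisoned with Pb(OAc)2, quinoline) returns at 30.

Step 18. The magnesium alkoxide formed from the free hydroxyl may trigger retro-aldol cleavage or C11 epimerisation, or close the β-lactone before the pyrrolyl reagent acylates. Fallback: the hydroxyl is masked during the acylation. Setting out from 33, silylation of both acidic groups (TESCl, imidazole) and cleavage of the silyl ester (K2CO3, aq MeOH) give the silyl ether acid F7. The same thioester and pyrrolyl Grignard sequence gives the protected ketone F8, and HF·pyridine in THF returns at 37.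

Step 4. Enantiofacial discrimination may be incomplete, because an unbranched aldehyde with a Lewis-basic ether oxygen fills the catalyst pocket less well than an aryl aldehyde, and an uncatalysed background crotylation would erode the enantiomeric purity on which C3 and C4 depend. Fallback: a stoichiometric chiral borane replaces the catalyst. Setting out from 6, (E)-but-2-ene 26 is metalated to the crotylpotassium 27 (n-BuLi, KOt-Bu, THF, −78 → −45 °C), which (−)-Ipc2BOMe and BF3·OEt2 convert into the (E)-crotylbis(isopinocampheyl)borane F9. Its addition to 6 at −78 °C, Si-face selective through the chair transition state, gives the borinate ester F10, and oxidative work-up (NaOH, H2O2) returns at 9.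

## Further compounds

F1 | step 20 | open-chain cross-metathesis product: 21 joined through an E C7=C8 bond to the former vinyl carbon of 37 | O[C@H]([C@H](C)/C=C/CC[C@H](C)[C@H]2CC(=O)N3C(=O)c4cccc(OCc5ccccc5)c4[C@@]3(OC)O2)[C@@H](C)C(=O)c1ccc[nH]1
F2 | step 20 | (7E) isomer of 39 | C[C@@H]1/C=C/CC[C@H](C)[C@H]2CC(=O)N3C(=O)c4cccc(OCc5ccccc5)c4[C@@]3(O[C@H]1[C@@H](C)C(=O)c1ccc[nH]1)O2
F3 | step 19 | 10b-(phenylthio) analogue of 21 (S-phenyl monothioketal, same spatial arrangement at the ketal carbon) | C=CCC[C@H](C)[C@H]2CC(=O)N3C(=O)c4cccc(OCc5ccccc5)c4[C@@]3(Sc6ccccc6)O2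
F4 | step 10 | (3R,4S)-4-methyl-3-[(triethylsilyl)oxy]oct-7-enamide | C=CCC[C@H](C)[C@H](O[Si](CC)(CC)CC)CC(N)=O
F5 | step 10 | 4-(benzyloxy)-3-imino-2-{(3R,4S)-4-methyl-3-[(triethylsilyl)oxy]oct-7-enoyl}isoindolin-1-one | C=CCC[C@H](C)[C@H](O[Si](CC)(CC)CC)CC(=O)N1C(=O)c2cccc(OCc3ccccc3)c2C1=N
F6 | step 15 | (2S,3R,4R)-1-[(tert-butyldimethylsilyl)oxy]-2,4-dimethylhex-5-yn-3-ol | O[C@H]([C@H](C)C#C)[C@@H](C)CO[Si](C)(C)C(C)(C)C
F7 | step 18 | (2R,3R,4R)-2,4-dimethyl-3-[(triethylsilyl)oxy]hex-5-enoic acid | CC[Si](CC)(CC)O[C@H]([C@H](C)C=C)[C@@H](C)C(=O)O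
F8 | step 18 | (2R,3R,4R)-2,4-dimethyl-1-(1H-pyrrol-2-yl)-3-[(triethylsilyl)oxy]hex-5-en-1-one | CC[Si](CC)(CC)O[C@H]([C@H](C)C=C)[C@@H](C)C(=O)c1ccc[nH]1
F9 | step 4 | (E)-but-2-enylbis(isopinocampheyl)borane, (−)-Ipc2B series from (+)-α-pinene | C/C=C/CB([C@@H]1C[C@@H]2C[C@H]([C@H]1C)C2(C)C)[C@@H]3C[C@@H]4C[C@H]([C@H]3C)C4(C)C
F10 | step 4 | bis(isopinocampheyl)borinate ester of 9, (−)-Ipc series | C=C[C@H](C)[C@H](OB([C@@H]1C[C@@H]2C[C@H]([C@H]1C)C2(C)C)[C@@H]3C[C@@H]4C[C@H]([C@H]3C)C4(C)C)CCOCc5ccc(OC)cc5
A1 | alternative 1 | macrobicyclic ketal bearing a (triisopropylsilyloxy)ethynyl group on the ketal carbon and a 2-oxo-2H-pyran-6-carbonyl group on nitrogen | C[C@@H]1CCCC[C@H](C)[C@H]2CC(=O)N(C(=O)C3=CC=CC(=O)O3)[C@](C#CO[Si](C(C)C)(C(C)C)C(C)C)(O[C@H]1[C@@H](C)C(=O)c1ccc[nH]1)O2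
A2 | alternative 1 | triisopropylsilyl ether of the target | C[C@@H]1CCCC[C@H](C)[C@H]2CC(=O)N3C(=O)c4cccc(O[Si](C(C)C)(C(C)C)C(C)C)c4[C@@]3(O[C@H]1[C@@H](C)C(=O)c1ccc[nH]1)O2
A3 | alternative 2 | tricyclic α-alkoxy acid with open C4–C12 chain, phenol as triisopropylsilyl ether, pyrrole as N-Boc (either epimer at the carboxyl-bearing carbon) | C[C@H](CCCC[C@H](C)[C@H]1CC(=O)N2C(=O)c3cccc(O[Si](C(C)C)(C(C)C)C(C)C)c3C2(C(=O)O)O1)[C@@H](O)[C@@H](C)C(=O)c1cccn1C(=O)OC(C)(C)C
A4 | alternative 2 | target protected as triisopropylsilyl ether and N-Boc pyrrole | C[C@@H]1CCCC[C@H](C)[C@H]2CC(=O)N3C(=O)c4cccc(O[Si](C(C)C)(C(C)C)C(C)C)c4[C@@]3(O[C@H]1[C@@H](C)C(=O)c1cccn1C(=O)OC(C)(C)C)O2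
A5 | alternative 3 | methyl 3-(benzyloxy)-2-iodobenzoate | COC(=O)c1cccc(OCc2ccccc2)c1I
A6 | alternative 3 | macrobicyclic 2-alkoxy-1,3-oxazin-4-one (acyl iminocarbonate) | C[C@@H]1CCCC[C@H](C)[C@H]2CC(=O)N=C(O[C@H]1[C@@H](C)C(=O)c1ccc[nH]1)O2
A7 | alternative 3 | benzyl ether of the target | C[C@@H]1CCCC[C@H](C)[C@H]2CC(=O)N3C(=O)c4cccc(OCc5ccccc5)c4[C@@]3(O[C@H]1[C@@H](C)C(=O)c1ccc[nH]1)O2
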